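## The problem

Compound 19 is a 2,5-diaryl-3,4-dimethyltetrahydrofuran. Ring A (4-hydroxyphenyl) sits on C2 and ring B on C5; ring B carries a hydroxyl para to C5 and, ortho to that hydroxyl, a 1-arylpropan-2-yl chain ending in ring C (a second 4-hydroxyphenyl). The oxolane has four contiguous stereocentres, (2S,3S,4R,5R): the aryl groups are cis to each other, the methyl groups are cis to each other, and each methyl is trans to the aryl group beside it. The fifth centre, the (R)-configured benzylic CH(CH3) of the side chain, is insulated from the ring by ring B. It can neither direct the ring centres nor be directed by them, so a reagent must set it, and any error in ring configuration then appears as a remote diastereomer that is hard to detect or remove. Within the ring the centres can be chained: a fixed C4 can dictate C5, C5 can dictate C2 through a cis ring closure, and C3 can be corrected by equilibration against C2 while it carries an ester. C2 and C5 are benzylic ether carbons para to oxygen. Acids ionise them (epimerisation, ring opening) and hydrogenolysis can cut them, so acid-labile phenol protection and a final demethylation are excluded and the last deprotection needs care. The feature the plan uses is the bond pair O1–C5 and C2–C3: C5 is benzylic and para to oxygen, so it can serve as the electrophilic donor carbon of a cyclopropane; C3, next to the methyl-bearing C4, can be a malonate carbon; and C2 with O1 is at the oxidation level of an aromatic aldehyde.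

## Retrosynthesis

**19 from 18.** The three O–H bonds are traced back to O–benzyl bonds in the tribenzyl ether 18. Benzyl is preferred to methyl (removal with BBr3 would open the bis-benzylic ether), to silyl (lost to methoxide and hot halide) and to acetal groups (acid). The forward step must cleave three aryl benzyl ethers faster than the two benzylic C–O bonds of the ring.

**18 from 15 by way of 17 and 16.** No skeletal bond is cut; the C3 methyl group is traced to the ester of 15 through mesylate 17 and alcohol 16. An ester at C3 pays twice: it makes C3 a carbon nucleophile for ring construction, and it makes C3 epimerisable so that the 2,3-trans relationship can be reached under thermodynamic control. Installing the methyl group directly by enolate methylation would offer neither advantage. The forward steps are a reduction, a sulfonylation and a hydride displacement, none of which touches a stereocentre.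

**15 from 13.** A second ester is added to C3, giving the malonate-derived diester 13 in which C3 is no longer stereogenic. Only C2, C4 and C5 remain to be controlled in ring formation. The forward reaction is a dealkoxycarbonylation followed by equilibration, which requires that the ester prefer the side away from the C2 aryl group.

**13 from 11 and 12.** O1–C5 and C2–C3 are cut together, a (3+2) retron leading to the cis-cyclopropane diester 11 and 4-(benzyloxy)benzaldehyde 12.
- Against the mirror-image pair O1–C2/C4–C5 (the same reaction with the aryl roles exchanged): this direction makes the aldehyde a commercial compound that can be used in excess.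
- Against a single C–O cut (cycloetherification of a 1,4-diol): that route would pass through freely ionising para-alkoxybenzylic cations at both carbinol carbons.
- Against cuts at C3–C4: these are treated under the roads not taken.
- Gain: a ring, two bonds and two stereocentres are exchanged for a cyclopropane with one adjustable element (its absolute configuration).
- Demand on the forward reaction: inversion at C5 and a 2,5-cis closure.

**11 from 8 and 10.** Both bonds from the malonate carbon are cut, a carbene-transfer retron leading to the (Z)-propenyl arene 8 and the malonate iodonium ylide 10. Ring closure of an arylidene malonate with a sulfur ethylide would give the trans cyclopropane. Double displacement on a cyclic sulfate would need an erythro diol and an SN2 step at an easily ionised benzylic carbon. Carbene transfer is stereospecific, so the cis geometry of 8 becomes the cis relationship in 11, and one choice of alkene face by the catalyst fixes both ring centres.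

**8 from 6 and 7.** The aryl–alkenyl bond is cut to the aryl bromide 6 and (Z)-prop-1-enylboronic acid 7. A cross-coupling with retention of alkene geometry is preferred to a Wittig ethylidenation of an aldehyde, which would give Z/E mixtures.

**6 from 5, and 5 from 2 and 4.** The side-chain centre is traced to the (E)-alkene 5 (addition of H2 only), and the C=C bond of 5 to ketone 2 and phosphonate 4. This is three steps from commercial compounds, against six or more for an auxiliary-controlled enolate alkylation. The forward reactions must give geometrically pure 5 and a face-selective hydrogenation that spares C–Br and O–benzyl bonds.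

**Starting materials.** Ketone 2 comes from the bromohydroxyacetophenone 1 by benzylation, 4 from the benzylic chloride 3 by an Arbuzov reaction, and 10 from dimethyl malonate 9.

## Roads not taken

**Alternative 1:** Prins cyclisation with pinacol ring contraction.
- Cut: C4–C5 together with C2–C3, with O1–C5 already present in an acetal. The precursor is the dioxolane A1 (ring B on the acetal carbon, ring A on C5 of the dioxolane, an (E)-but-2-en-2-yl group on C4).
- Key step: SnCl4 would open the acetal at the allylic oxygen to an oxocarbenium ion. The alkene would attack it in a chair-like Prins closure (C4–C5, methyl equatorial and hence trans to ring B). The benzylic carbon would then migrate to the tertiary cation (C2–C3) while the carbinol carbon becomes a formyl group, giving the 3-formyl oxolane A2.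
- Merits: one step makes both C–C bonds and the ring. The absolute configuration comes from a diol carbon, not from a carbene transfer. After the key step a single decarbonylation would reach 18, against four steps in the chosen plan; in end-game economy this road is the better one.
- Weak points:
  - Both C–O carbons that must survive are para-alkoxybenzylic, so SnCl4 can ionise the wrong acetal bond or the benzylic C–O bond of A1 and erase the one centre that carries the absolute information.
  - The tertiary cation is generated among three electron-rich benzyloxyarenes.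
  - C3 is created quaternary in A2, and its formyl group must be removed with retention by stoichiometric Rh(PPh3)3Cl at a neopentyl-type aldehyde.
  - A1 needs an enantiopure diol and a stereodefined trisubstituted alkene, which is no shorter than making 11.
- Comparison: against the shorter end game, the chosen plan offers an annulation established for these partners (alkoxyaryl donor, aromatic aldehyde) and a C3 centre fixed by equilibration instead of a stereoretentive extrusion.

**Alternative 2:** carbene C–H insertion to a dihydrobenzofuran, then ring opening.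
- Cut: the bond between the side-chain stereocentre and its CH2 neighbour, so this road concerns only the ring B fragment.
- Key step: the aryldiazoacetate A3 would be converted by a chiral dirhodium carboxylate (Rh2(PTTL)4, with the enantiomer chosen to give A4) into a carbene that inserts into the benzylic O–CH2 bond, closing the cis-dihydrobenzofuran A4. For the (R) side chain the (2R,3S) enantiomer of A4 is required.
- Merits: enantioselective C–H insertion of this kind is well documented for exactly this substrate class. In the reliability of the enantio-determining event it is probably ahead of the hydrogenation of a hindered ortho-alkoxy alkene used here.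
- Weak points:
  - A4 must still be opened at its benzylic C–O bond. Hydrogenolysis would also remove the bromine and the benzyl ether, so a coupling handle and the protection would have to be reinstalled.
  - The ester must then be taken down to methyl in three further steps.
  - The four ring stereocentres, the core of the problem, are not addressed.
- Comparison: the chosen plan reaches 6 in three steps with the bromine intact, and keeps an auxiliary route in reserve.

**Alternative 3:** 5-exo radical cyclisation of a bis-benzylic bromo ether.
- Cut: C3–C4.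
- Key step: Bu3SnH and AIBN would generate the C3 radical of the bromo ether A5. It would add 5-exo-trig to the vinyl group on C5, and the exocyclic radical would end as the C4 methyl group, giving A6, which is the same compound as 18.
- Merits: both methyl groups arrive in place and no ester has to be excised. After ring formation this road saves four steps and is clearly the most economical.
- Weak points:
  - Two stereocentres (C3, C4) are formed in one radical step under Beckwith–Houk control. The required 2,3-trans/3,4-cis/4,5-trans pattern puts the two methyl groups cis, so only modest selectivity can be expected.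
  - A5 is an ether between two different, enantiopure, para-alkoxybenzylic secondary alcohols. Forming it without ionisation at either carbon is difficult, and the β-bromo ether is prone to elimination.
  - Tin is used in stoichiometric amount.
- Comparison: against the step saving, the chosen plan offers a defined origin for every ring centre (C5 by inversion, C2 by cis closure, C3 by equilibration) and a convergent union of two simple fragments.

Key step: step 8

Remark: the sense of induction of the two chiral catalysts (steps 4 and 7) is assigned by analogy with simpler alkenes; both ligand antipodes are accessible, and the one that delivers the drawn configuration is to be used.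

In the step names, Ar(B) stands for 4-(benzyloxy)-3-{(2R)-1-[4-(benzyloxy)phenyl]propan-2-yl}phenyl; full names are in the compound list.

## Route

Step 1
Reactants: 1 1-(5-bromo-2-hydroxyphenyl)ethan-1-one
Product: 2 1-[2-(benzyloxy)-5-bromophenyl]ethan-1-one
Conditions: BnBr, K2CO3, DMF, 60 °C
Reagents that add atoms: benzyl bromide, BrCc1ccccc1
Why: Williamson ether synthesis; carbonate is basic enough for the hydrogen-bonded ortho-acyl phenol, and the benzyl ether should survive every later step up to the final hydrogenolysis.

Step 2
Reactants: 3 1-(benzyloxy)-4-(chloromethyl)benzene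
Product: 4 diethyl {[4-(benzyloxy)phenyl]methyl}phosphonate
Conditions: P(OEt)3 (neat), 140 °C
Reagents that add atoms: triethyl phosphite, CCOP(OCC)OCC
Why: Michaelis–Arbuzov reaction of a reactive benzylic chloride; chloroethane distils off and drives the reaction.

Step 3
Reactants: 2 1-[2-(benzyloxy)-5-bromophenyl]ethan-1-one, 4 diethyl {[4-(benzyloxy)phenyl]methyl}phosphonate
Product: 5 1-(benzyloxy)-2-{(1E)-1-[4-(benzyloxy)phenyl]prop-1-en-2-yl}-4-bromobenzene
Conditions: KOt-Bu, THF, 0 °C → reflux; (E)-isomer isolated by crystallisation
Reagents that add atoms: none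
Why: Horner–Wadsworth–Emmons olefination of an aryl methyl ketone with a benzylic phosphonate carbanion, which favours the alkene with the two aryl groups trans. The (E)-isomer must be freed of (Z), since the two would be hydrogenated to opposite enantiomers; (Z)-rich mother liquor can be re-equilibrated with catalytic iodine.

Step 4
Reactants: 5 1-(benzyloxy)-2-{(1E)-1-[4-(benzyloxy)phenyl]prop-1-en-2-yl}-4-bromobenzene
Product: 6 1-(benzyloxy)-2-{(2R)-1-[4-(benzyloxy)phenyl]propan-2-yl}-4-bromobenzene
Conditions: [Ir(cod)(L)][B(C6H3(CF3)2)4] (2 mol %), L = (S)-4-tert-butyl-2-[2-(di-o-tolylphosphino)phenyl]-4,5-dihydrooxazole, H2 (50 bar), CH2Cl2, rt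
Reagents that add atoms: none
Why: Iridium–phosphinooxazoline asymmetric hydrogenation of an unfunctionalised trisubstituted (E)-1,2-diarylpropene; the ligand selects the alkene face and so sets the (R) side-chain centre (the (S)-ligand is the one known to give (R)-alkanes from (E)-1,2-diarylpropenes). This cationic catalyst should leave C–Br and O–benzyl bonds intact.

Step 5
Reactants: 6 1-(benzyloxy)-2-{(2R)-1-[4-(benzyloxy)phenyl]propan-2-yl}-4-bromobenzene, 7 (Z)-prop-1-en-1-ylboronic acid
Product: 8 1-(benzyloxy)-2-{(2R)-1-[4-(benzyloxy)phenyl]propan-2-yl}-4-[(1Z)-prop-1-en-1-yl]benzene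
Conditions: Pd(dppf)Cl2 (5 mol %), K2CO3, 1,4-dioxane/H2O, 80 °C
Reagents that add atoms: none
Why: Suzuki–Miyaura coupling; transmetalation and reductive elimination proceed with retention at the alkenyl carbon, so the (Z) geometry of the boronic acid should pass into the propenyl arene.

Step 6
Reactants: 9 dimethyl malonate
Product: 10 dimethyl 2-(phenyl-λ3-iodanylidene)propanedioate
Conditions: PhI(OAc)2, KOH, MeCN, 0 °C
Reagents that add atoms: (diacetoxyiodo)benzene, CC(=O)OI(OC(C)=O)c1ccccc1
Why: Ligand exchange of the malonate anion at hypervalent iodine gives the isolable iodonium ylide, a safer and more reactive stand-in for dimethyl diazomalonate; it is kept cold and used soon after preparation.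

Step 7
Reactants: 8 1-(benzyloxy)-2-{(2R)-1-[4-(benzyloxy)phenyl]propan-2-yl}-4-[(1Z)-prop-1-en-1-yl]benzene, 10 dimethyl 2-(phenyl-λ3-iodanylidene)propanedioate
Product: 11 dimethyl (2S,3S)-2-Ar(B)-3-methylcyclopropane-1,1-dicarboxylate (aryl and methyl cis)
Conditions: Cu(MeCN)4PF6 (10 mol %), chiral side-arm bis(oxazoline) ligand (12 mol %), 4 Å MS, PhMe, 0 °C → rt
Reagents that add atoms: none
Why: Monovalent copper decomposes the ylide to a copper malonyl carbene that adds to the alkene in one stereospecific syn event, so the (Z) geometry of 8 becomes the cis aryl/methyl pair of 11; enantioselective carbene transfer from malonate iodonium ylides with chiral bis(oxazoline) copper catalysts is established for cis-1,2-disubstituted aryl alkenes. Both ring centres follow from the single choice of alkene face made by the ligand; the remote side-chain centre is not expected to interfere.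

Step 8
Reactants: 11 dimethyl (2S,3S)-2-Ar(B)-3-methylcyclopropane-1,1-dicarboxylate, 12 4-(benzyloxy)benzaldehyde
Product: 13 dimethyl (2R,4R,5R)-2-[4-(benzyloxy)phenyl]-5-Ar(B)-4-methyloxolane-3,3-dicarboxylate
Conditions: Sn(OTf)2 (10 mol %), 12 (3 equiv), CH2Cl2, 0 °C → rt
Reagents that add atoms: none
Why: Sn(OTf)2 chelates the geminal diester of 11 and polarises the bond from the malonate carbon to the benzylic carbon, which the para-benzyloxy group stabilises; the carbonyl oxygen of 12 attacks that carbon from the side opposite the departing malonate (SN2-like displacement on an intimate ion pair) and forms O1–C5 with inversion. The tin malonate enolate then adds to the (E)-oxocarbenium carbon and forms C2–C3. The closest known reaction type is the Lewis-acid-catalysed (3+2) annulation of 2-aryl cyclopropane-1,1-diesters with aldehydes to 2,5-cis-tetrahydrofurans, which is documented for electron-rich aryl donors, aromatic aldehydes and 2,3-disubstituted cyclopropanes. The oxolane closes through C2–C3 in an aldol-type 5-endo-trig (enolexo) attack on the oxocarbenium ion, O1–C5 having been made intermolecularly. C5 is controlled by the benzylic carbon of 11 through inversion, which turns the cis aryl/methyl pair of the cyclopropane into the 4,5-trans pair; C2 is controlled by C5 through an envelope transition state with both aryl groups pseudo-equatorial, which gives the 2,5-cis ring; C4 is carried over unchanged from the methyl-bearing carbon of 11. The step needs direct displacement to outrun ionisation to a free benzylic cation and the kinetic cis product not to be re-opened; excess aldehyde, a low catalyst loading and a stop at full conversion serve this, and the 4,5-trans arrangement is also the less crowded one, so leakage through the open zwitterion is expected to converge on the same C5 configuration. Regiochemistry is secured by the aryl group, since only the aryl-bearing C–C bond of the cyclopropane is polarised enough to break.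

Step 9
Reactants: 13 dimethyl (2R,4R,5R)-2-[4-(benzyloxy)phenyl]-5-Ar(B)-4-methyloxolane-3,3-dicarboxylate
Product: 15 methyl (2S,3S,4R,5R)-2-[4-(benzyloxy)phenyl]-5-Ar(B)-4-methyloxolane-3-carboxylate, via C3-epimeric monoester mixture 14 (not isolated)
Conditions: LiCl, H2O, DMSO, 150 °C; then NaOMe (cat.), MeOH/THF, rt
Reagents that add atoms: none
Why: Krapcho dealkoxycarbonylation: chloride demethylates one ester, the carboxylate loses CO2 and protonation gives 14 as C3 epimers. Methoxide then equilibrates C3 through the ester enolate to the isomer with the ester trans to the C2 aryl group and cis only to the smaller C4 methyl group. Ring opening by β-elimination of O1 would be the reverse of a 5-endo-trig closure and is not expected to compete at room temperature.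

Step 10
Reactants: 15 methyl (2S,3S,4R,5R)-2-[4-(benzyloxy)phenyl]-5-Ar(B)-4-methyloxolane-3-carboxylate
Product: 16 [(2S,3R,4R,5R)-2-[4-(benzyloxy)phenyl]-5-Ar(B)-4-methyloxolan-3-yl]methanol
Conditions: LiAlH4, THF, 0 °C
Reagents that add atoms: none
Why: Hydride reduction of the ester to the primary alcohol; no stereocentre is involved (the change of the C3 descriptor is formal) and benzyl ethers and the oxolane are inert.

Step 11
Reactants: 16 [(2S,3R,4R,5R)-2-[4-(benzyloxy)phenyl]-5-Ar(B)-4-methyloxolan-3-yl]methanol
Product: 17 [(2S,3R,4R,5R)-2-[4-(benzyloxy)phenyl]-5-Ar(B)-4-methyloxolan-3-yl]methyl methanesulfonate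
Conditions: MsCl, Et3N, CH2Cl2, 0 °C
Reagents that add atoms: methanesulfonyl chloride, CS(=O)(=O)Cl
Why: Sulfonylation of a primary alcohol under basic conditions, which avoids any acid that could ionise C2 or C5.

Step 12
Reactants: 17 [(2S,3R,4R,5R)-2-[4-(benzyloxy)phenyl]-5-Ar(B)-4-methyloxolan-3-yl]methyl methanesulfonate
Product: 18 (2S,3S,4R,5R)-2-[4-(benzyloxy)phenyl]-5-Ar(B)-3,4-dimethyloxolane
Conditions: LiBHEt3, THF, 0 °C → 50 °C
Reagents that add atoms: none
Why: SN2 displacement of a primary mesylate by the strong hydride donor LiBHEt3 (deoxygenation by way of a sulfonate); the β-branched centre is still accessible to this reagent and no stereocentre is touched.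

Step 13
Reactants: 18 (2S,3S,4R,5R)-2-[4-(benzyloxy)phenyl]-5-Ar(B)-3,4-dimethyloxolane
Product: 19 4-[(2S,3S,4R,5R)-5-{4-hydroxy-3-[(2R)-1-(4-hydroxyphenyl)propan-2-yl]phenyl}-3,4-dimethyloxolan-2-yl]phenol
Conditions: H2 (1 atm), 10% Pd/C, EtOAc, rt
Reagents that add atoms: none
Why: Hydrogenolysis of three aryl benzyl ethers on palladium in a neutral aprotic solvent; aryl benzyl ethers are cleaved much faster than the dialkyl benzylic C–O bonds of the ring, and the reaction is stopped once three equivalents of hydrogen are taken up.

## Compound list

1 | 1-(5-bromo-2-hydroxyphenyl)ethan-1-one (5'-bromo-2'-hydroxyacetophenone) | CC(=O)c1cc(Br)ccc1O | starting material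
2 | 1-[2-(benzyloxy)-5-bromophenyl]ethan-1-one | CC(=O)c1cc(Br)ccc1OCc1ccccc1 | intermediate
3 | 1-(benzyloxy)-4-(chloromethyl)benzene (4-(benzyloxy)benzyl chloride) | ClCc1ccc(OCc2ccccc2)cc1 | starting material
4 | diethyl {[4-(benzyloxy)phenyl]methyl}phosphonate | CCOP(=O)(OCC)Cc1ccc(OCc2ccccc2)cc1 | intermediate
5 | 1-(benzyloxy)-2-{(1E)-1-[4-(benzyloxy)phenyl]prop-1-en-2-yl}-4-bromobenzene | C/C(=C\c1ccc(OCc2ccccc2)cc1)c1cc(Br)ccc1OCc1ccccc1 | intermediate
6 | 1-(benzyloxy)-2-{(2R)-1-[4-(benzyloxy)phenyl]propan-2-yl}-4-bromobenzene | Brc1ccc(OCc2ccccc2)c([C@H](C)Cc2ccc(OCc3ccccc3)cc2)c1 | intermediate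
7 | (Z)-prop-1-en-1-ylboronic acid | C/C=C\B(O)O | starting material
8 | 1-(benzyloxy)-2-{(2R)-1-[4-(benzyloxy)phenyl]propan-2-yl}-4-[(1Z)-prop-1-en-1-yl]benzene | C/C=C\c1ccc(OCc2ccccc2)c([C@H](C)Cc2ccc(OCc3ccccc3)cc2)c1 | intermediate
9 | dimethyl malonate | COC(=O)CC(=O)OC | starting material
10 | dimethyl 2-(phenyl-λ3-iodanylidene)propanedioate (phenyliodonium bis(methoxycarbonyl)methanide) | COC(=O)[C-](C(=O)OC)[I+]c1ccccc1 | intermediate
11 | dimethyl (2S,3S)-2-{4-(benzyloxy)-3-[(2R)-1-[4-(benzyloxy)phenyl]propan-2-yl]phenyl}-3-methylcyclopropane-1,1-dicarboxylate (aryl and methyl cis) | C[C@H]1[C@@H](c2ccc(OCc3ccccc3)c([C@H](C)Cc3ccc(OCc4ccccc4)cc3)c2)C1(C(=O)OC)C(=O)OC | intermediate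
12 | 4-(benzyloxy)benzaldehyde | O=Cc1ccc(OCc2ccccc2)cc1 | starting material
13 | dimethyl (2R,4R,5R)-2-[4-(benzyloxy)phenyl]-5-{4-(benzyloxy)-3-[(2R)-1-[4-(benzyloxy)phenyl]propan-2-yl]phenyl}-4-methyloxolane-3,3-dicarboxylate | C[C@@H]1C(C(=O)OC)(C(=O)OC)[C@@H](c2ccc(OCc3ccccc3)cc2)O[C@H]1c1ccc(OCc2ccccc2)c([C@H](C)Cc2ccc(OCc3ccccc3)cc2)c1 | intermediate
14 | methyl (2S,4R,5R)-2-[4-(benzyloxy)phenyl]-5-{4-(benzyloxy)-3-[(2R)-1-[4-(benzyloxy)phenyl]propan-2-yl]phenyl}-4-methyloxolane-3-carboxylate, mixture of C3 epimers (not isolated) | C[C@@H]1C(C(=O)OC)[C@@H](c2ccc(OCc3ccccc3)cc2)O[C@H]1c1ccc(OCc2ccccc2)c([C@H](C)Cc2ccc(OCc3ccccc3)cc2)c1 | intermediate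
15 | methyl (2S,3S,4R,5R)-2-[4-(benzyloxy)phenyl]-5-{4-(benzyloxy)-3-[(2R)-1-[4-(benzyloxy)phenyl]propan-2-yl]phenyl}-4-methyloxolane-3-carboxylate | C[C@@H]1[C@H](C(=O)OC)[C@@H](c2ccc(OCc3ccccc3)cc2)O[C@H]1c1ccc(OCc2ccccc2)c([C@H](C)Cc2ccc(OCc3ccccc3)cc2)c1 | intermediate
16 | [(2S,3R,4R,5R)-2-[4-(benzyloxy)phenyl]-5-{4-(benzyloxy)-3-[(2R)-1-[4-(benzyloxy)phenyl]propan-2-yl]phenyl}-4-methyloxolan-3-yl]methanol | C[C@@H]1[C@H](CO)[C@@H](c2ccc(OCc3ccccc3)cc2)O[C@H]1c1ccc(OCc2ccccc2)c([C@H](C)Cc2ccc(OCc3ccccc3)cc2)c1 | intermediate
17 | [(2S,3R,4R,5R)-2-[4-(benzyloxy)phenyl]-5-{4-(benzyloxy)-3-[(2R)-1-[4-(benzyloxy)phenyl]propan-2-yl]phenyl}-4-methyloxolan-3-yl]methyl methanesulfonate | C[C@@H]1[C@H](COS(C)(=O)=O)[C@@H](c2ccc(OCc3ccccc3)cc2)O[C@H]1c1ccc(OCc2ccccc2)c([C@H](C)Cc2ccc(OCc3ccccc3)cc2)c1 | intermediate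
18 | (2S,3S,4R,5R)-2-[4-(benzyloxy)phenyl]-5-{4-(benzyloxy)-3-[(2R)-1-[4-(benzyloxy)phenyl]propan-2-yl]phenyl}-3,4-dimethyloxolane | C[C@@H]1[C@H](C)[C@@H](c2ccc(OCc3ccccc3)cc2)O[C@H]1c1ccc(OCc2ccccc2)c([C@H](C)Cc2ccc(OCc3ccccc3)cc2)c1 | intermediate
19 | 4-[(2S,3S,4R,5R)-5-{4-hydroxy-3-[(2R)-1-(4-hydroxyphenyl)propan-2-yl]phenyl}-3,4-dimethyloxolan-2-yl]phenol (CNP0232576.1) | C[C@@H]1[C@H](C)[C@@H](c2ccc(O)cc2)O[C@H]1c1ccc(O)c([C@H](C)Cc2ccc(O)cc2)c1 | target

## Step count and least certain steps

Total: 13 steps (steps 2 and 6 prepare the phosphonate and the ylide off the main line). Longest linear sequence: 11 steps (1 → 2 → 5 → 6 → 8 → 11 → 13 → 15 → 16 → 17 → 18 → 19).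

**Step 8 (key step).** The most likely failure is loss of stereochemical fidelity at C5. The donor ring of 11 carries an alkyl group besides the para-benzyloxy group, and the cis methyl group slows backside attack. Ionisation to the open benzylic cation, with cis-to-trans isomerisation of the cyclopropane, may therefore compete with direct displacement, and slow turnover would expose the kinetic 2,5-cis product to re-opening. Because 11 ends an eight-step line and its ring configuration cannot be read against the remote side-chain centre, such leakage would also be hard to diagnose.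

Fallback: exchange the roles of the two aryl groups, which the local symmetry of the 2,5-diaryl-3,4-dimethyl core allows. The fallback sets out from 6 and 12 and returns at 18. Bromine–lithium exchange on 6 (n-BuLi, THF, −78 °C) and formylation with DMF would give the ring B aldehyde F1. Z-selective Wittig ethylidenation of 12 (EtPPh3Br, KN(SiMe3)2, THF, −78 °C) would give the (Z)-propenyl arene F2. Cyclopropanation of F2 with 10 as in step 7, with the antipodal ligand, would give the simple cis-cyclopropane F3. Its enantiomeric purity can be measured and raised by crystallisation, its donor ring is the less electron-rich one, and it can be used in excess and recovered to show whether configuration is being lost. Sn(OTf)2-catalysed annulation of F3 with F1 would give the regioisomeric oxolane diester F4 (in target numbering, O1–C2 by inversion and C4–C5 by aldol closure). Krapcho decarboxylation and equilibration would give the monoester F5, LiAlH4 the alcohol F6 and MsCl the mesylate F7, which LiBHEt3 would reduce to 18.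

**Step 7.** The most likely failure is insufficient facial selectivity of carbene transfer to this cis-disubstituted, fully elaborated alkene; partial loss of the cis geometry through stepwise addition to the electron-rich styrene is a lesser concern. The unwanted ring epimer differs from 11 only relative to the distant side-chain centre and would be carried forward unnoticed.

Fallback, from 8 back to 11: abandon catalyst control. Cyclopropanation of 8 with 10 under the achiral dirhodium tetracarboxylate Rh2(esp)2 (CH2Cl2, 0 °C → rt), a robust stereospecific carbene transfer, should give 11 together with its ring epimer, the (2R,3R)-cyclopropane F8. The two would be separated by preparative chromatography on a chiral stationary phase, which distinguishes the locally mirror-image rings, and only 11 taken on.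

**Step 4.** The most likely failure is slow or poorly face-selective hydrogenation, because the ortho-benzyloxy group twists ring B out of the alkene plane and crowds the catalyst. Any (Z)-isomer left in 5 would be reduced to the enantiomer.

Fallback, from 2 and 3 to 6 by auxiliary-controlled alkylation. The Willgerodt–Kindler reaction of 2 (S8, morpholine, 130 °C) would give the thiomorpholide F9, hydrolysed (KOH, aqueous EtOH, reflux) to the arylacetic acid F10. Acylation of (R)-4-benzyl-1,3-oxazolidin-2-one (pivaloyl chloride, Et3N; then the lithiated auxiliary) would give the imide F11. Its sodium enolate (NaN(SiMe3)2, THF, −78 °C) would be alkylated by 3 (with NaI) on the face away from the auxiliary benzyl group, giving the (2R)-alkylated imide F12. LiBH4 would release the auxiliary and give the primary alcohol F13; tosylation would give the tosylate F14, which LiBHEt3 would reduce to the methyl group of 6.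

**Step 13.** The most likely failure is over-reduction: hydrogenolytic cleavage of the C2–O1 or C5–O1 bond, both benzylic ethers of para-oxygenated arenes, which become more labile once the phenols are free.

Fallback, from 18 to 19 without hydrogen or acid: nucleophilic debenzylation with sodium ethanethiolate (NaSEt, DMF, 110 °C, then mild acidification). This is an SN2 dealkylation at the three benzyl carbons that cannot touch the secondary dialkyl ether carbons of the ring; it makes no new isolated compound.

## Further compounds

F1 | step 8 | 4-(benzyloxy)-3-{(2R)-1-[4-(benzyloxy)phenyl]propan-2-yl}benzaldehyde | O=Cc1ccc(OCc2ccccc2)c([C@H](C)Cc2ccc(OCc3ccccc3)cc2)c1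
F2 | step 8 | 1-(benzyloxy)-4-[(1Z)-prop-1-en-1-yl]benzene | C/C=C\c1ccc(OCc2ccccc2)cc1
F3 | step 8 | dimethyl (2R,3R)-2-[4-(benzyloxy)phenyl]-3-methylcyclopropane-1,1-dicarboxylate (aryl and methyl cis) | C[C@@H]1[C@H](c2ccc(OCc3ccccc3)cc2)C1(C(=O)OC)C(=O)OC
F4 | step 8 | dimethyl (2S,4S,5S)-5-[4-(benzyloxy)phenyl]-2-{4-(benzyloxy)-3-[(2R)-1-[4-(benzyloxy)phenyl]propan-2-yl]phenyl}-4-methyloxolane-3,3-dicarboxylate | C[C@@H]1[C@@H](c2ccc(OCc3ccccc3)cc2)O[C@@H](c2ccc(OCc3ccccc3)c([C@H](C)Cc3ccc(OCc4ccccc4)cc3)c2)C1(C(=O)OC)C(=O)OC
F5 | step 8 | methyl (2R,3R,4S,5S)-5-[4-(benzyloxy)phenyl]-2-{4-(benzyloxy)-3-[(2R)-1-[4-(benzyloxy)phenyl]propan-2-yl]phenyl}-4-methyloxolane-3-carboxylate | COC(=O)[C@@H]1[C@H](C)[C@@H](c2ccc(OCc3ccccc3)cc2)O[C@H]1c1ccc(OCc2ccccc2)c([C@H](C)Cc2ccc(OCc3ccccc3)cc2)c1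
F6 | step 8 | [(2R,3S,4S,5S)-5-[4-(benzyloxy)phenyl]-2-{4-(benzyloxy)-3-[(2R)-1-[4-(benzyloxy)phenyl]propan-2-yl]phenyl}-4-methyloxolan-3-yl]methanol | OC[C@@H]1[C@H](C)[C@@H](c2ccc(OCc3ccccc3)cc2)O[C@H]1c1ccc(OCc2ccccc2)c([C@H](C)Cc2ccc(OCc3ccccc3)cc2)c1
F7 | step 8 | [(2R,3S,4S,5S)-5-[4-(benzyloxy)phenyl]-2-{4-(benzyloxy)-3-[(2R)-1-[4-(benzyloxy)phenyl]propan-2-yl]phenyl}-4-methyloxolan-3-yl]methyl methanesulfonate | CS(=O)(=O)OC[C@@H]1[C@H](C)[C@@H](c2ccc(OCc3ccccc3)cc2)O[C@H]1c1ccc(OCc2ccccc2)c([C@H](C)Cc2ccc(OCc3ccccc3)cc2)c1
F8 | step 7 | dimethyl (2R,3R)-2-{4-(benzyloxy)-3-[(2R)-1-[4-(benzyloxy)phenyl]propan-2-yl]phenyl}-3-methylcyclopropane-1,1-dicarboxylate (ring epimer of 11) | C[C@@H]1[C@H](c2ccc(OCc3ccccc3)c([C@H](C)Cc3ccc(OCc4ccccc4)cc3)c2)C1(C(=O)OC)C(=O)OC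
F9 | step 4 | 2-[2-(benzyloxy)-5-bromophenyl]-1-(morpholin-4-yl)ethane-1-thione | S=C(Cc1cc(Br)ccc1OCc1ccccc1)N1CCOCC1
F10 | step 4 | [2-(benzyloxy)-5-bromophenyl]acetic acid | OC(=O)Cc1cc(Br)ccc1OCc1ccccc1
F11 | step 4 | (4R)-4-benzyl-3-{[2-(benzyloxy)-5-bromophenyl]acetyl}-1,3-oxazolidin-2-one | O=C(Cc1cc(Br)ccc1OCc1ccccc1)N1[C@H](Cc2ccccc2)COC1=O
F12 | step 4 | (4R)-4-benzyl-3-{(2R)-2-[2-(benzyloxy)-5-bromophenyl]-3-[4-(benzyloxy)phenyl]propanoyl}-1,3-oxazolidin-2-one | O=C([C@H](Cc1ccc(OCc2ccccc2)cc1)c1cc(Br)ccc1OCc1ccccc1)N1[C@H](Cc2ccccc2)COC1=O
F13 | step 4 | (2R)-2-[2-(benzyloxy)-5-bromophenyl]-3-[4-(benzyloxy)phenyl]propan-1-ol | OC[C@H](Cc1ccc(OCc2ccccc2)cc1)c1cc(Br)ccc1OCc1ccccc1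
F14 | step 4 | (2R)-2-[2-(benzyloxy)-5-bromophenyl]-3-[4-(benzyloxy)phenyl]propyl 4-methylbenzenesulfonate | Cc1ccc(cc1)S(=O)(=O)OC[C@H](Cc1ccc(OCc2ccccc2)cc1)c1cc(Br)ccc1OCc1ccccc1
F0 | step 13 | none | none
A1 | alternative 1 | (5R)-2-{4-(benzyloxy)-3-[(2R)-1-[4-(benzyloxy)phenyl]propan-2-yl]phenyl}-5-[4-(benzyloxy)phenyl]-4-[(2E)-but-2-en-2-yl]-1,3-dioxolane (acetal carbon and C4 not defined; both are lost as stereocentres) | C/C=C(\C)C1OC(c2ccc(OCc3ccccc3)c([C@H](C)Cc3ccc(OCc4ccccc4)cc3)c2)O[C@@H]1c1ccc(OCc2ccccc2)cc1
A2 | alternative 1 | (2R,3R,4R,5R)-2-[4-(benzyloxy)phenyl]-5-{4-(benzyloxy)-3-[(2R)-1-[4-(benzyloxy)phenyl]propan-2-yl]phenyl}-3,4-dimethyloxolane-3-carbaldehyde (formyl cis to both aryl groups) | C[C@@H]1[C@](C=O)(C)[C@@H](c2ccc(OCc3ccccc3)cc2)O[C@H]1c1ccc(OCc2ccccc2)c([C@H](C)Cc2ccc(OCc3ccccc3)cc2)c1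
A3 | alternative 2 | methyl 2-[2-{[4-(benzyloxy)phenyl]methoxy}-5-bromophenyl]-2-diazoacetate | COC(=O)C(=[N+]=[N-])c1cc(Br)ccc1OCc1ccc(OCc2ccccc2)cc1
A4 | alternative 2 | methyl (2R,3S)-2-[4-(benzyloxy)phenyl]-5-bromo-2,3-dihydro-1-benzofuran-3-carboxylate (cis) | COC(=O)[C@@H]1[C@H](c2ccc(OCc3ccccc3)cc2)Oc2ccc(Br)cc21
A5 | alternative 3 | 1-(benzyloxy)-4-[(1R)-1-{(1R)-1-[4-(benzyloxy)phenyl]-2-bromopropoxy}prop-2-en-1-yl]-2-{(2R)-1-[4-(benzyloxy)phenyl]propan-2-yl}benzene (bromine-bearing carbon as a mixture) | CC(Br)[C@@H](c1ccc(OCc2ccccc2)cc1)O[C@H](C=C)c1ccc(OCc2ccccc2)c([C@H](C)Cc2ccc(OCc3ccccc3)cc2)c1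
A6 | alternative 3 | (2S,3S,4R,5R)-2-[4-(benzyloxy)phenyl]-5-{4-(benzyloxy)-3-[(2R)-1-[4-(benzyloxy)phenyl]propan-2-yl]phenyl}-3,4-dimethyloxolane (identical with 18) | C[C@@H]1[C@H](C)[C@@H](c2ccc(OCc3ccccc3)cc2)O[C@H]1c1ccc(OCc2ccccc2)c([C@H](C)Cc2ccc(OCc3ccccc3)cc2)c1
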